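The pitfall of the ash run is a straight line: product climbs from 6.4% to 23.0% almost evenly between 1.00 min and 4.00 min, but starting material has fallen to 70.2%, so a slowing rate can hide within the scatter of 0.3 percentage points.

| flask | starting material | acid | scavenger | protic impurity | remark | time |
|---|---|---|---|---|---|---|
| ash | 0.20 M | 6 mM | 0.16 M | 0.020 M | run made earlier |  |
| flask | 0.20 M | 6.00 mM | 0.160 M | 0.0400 M |  | 20 min |

ash run (percent of the starting material charged)

| time / min | starting material / % | product / % |
|---|---|---|
| 1.00 | 90.4 | 6.4 |
| 2.00 | 82.2 | 11.9 |
| 3.00 | 76.0 | 17.8 |
| 4.00 | 70.2 | 23.0 |

(each reading ± 0.3 percentage points)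

- acid is the free proton; pH is minus the decimal logarithm of its molar concentration
- what has gone from starting material into another species counts as reacted, even if it can come back
- no earlier run changes the charge of protic impurity; that part of a forecast is a guess

- part of the starting material that has reacted at 20 min
- pH of the solution at 20 min

This reckoning takes the end state as starting material gone and acid returned at each turnover, so the decay is pseudo-first-order, with rate κ[acid][starting material]. Product gained over that span, divided by the minutes, the mean starting material and the acid charge, gives 11.5 M⁻¹ min⁻¹. This reading is the acid clock κ, and it turns an acid level into a half-life τ = ln(2)/(κ[acid]). In the flask τ is 10.1 min, so 20 min gives 74.8% reacted, with the impurity charge left out as a guess. Unchanged acid gives pH 2.22.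

The forecast gave 72% and pH 2.35, with the remark "That looks zero-order".

The flask gives 77.5% reacted and pH 2.21.

    weak acid ⇌ conjugate base + acid, settled at all times (K = 7.90 × 10⁻⁵ M)
    starting material + acid → weak acid + acid + product (k = 11.0 M⁻¹ min⁻¹)
    starting material → weak acid + product (k = 0.00140 min⁻¹)
    starting material + protic impurity → quenched substrate (k = 0.230 M⁻¹ min⁻¹)
    weak acid + scavenger → scavenged by-product (k = 8.40 M⁻¹ min⁻¹)
    starting material + weak acid ⇌ idle adduct, settled at all times (K = 10.0 M⁻¹)

That is 2.7 points above the reckoning, and at 20 min quenched substrate in the flask holds 7.32% of the charge. Put to use again, τ of 10.1 min fits the flask's second stretch: starting material goes from 45.0% at 10.0 min to 22.5% at 20.0 min, about half.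

A neighbour flask charged with 0.0024 M of acid has τ = 25.1 min, so the clock gives 42.4% at 20 min. Computed, that flask holds 40.3% product and has 51.6% reacted.

(All runs are calculated for substances that don't exist, and the scatter is random.)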